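I choose to reckon this flask from the west run rather than the east one, since the west run holds the same catalyst, 2.5 µM, and differs in its substrate, 0.75 mM against 0.50 mM.

| setting | north-west | east | west | flask |
|---|---|---|---|---|
| substrate | 0.50 mM | 0.50 mM | 0.75 mM | 0.50 mM |
| catalyst | 1.2 µM | 1.9 µM | 2.5 µM | 2.5 µM |
| remark | run made earlier | run made earlier | run made earlier |  |
| time |  |  |  | 3.0 min |

| run | time / min | isomer of the product / % | target / % |
|---|---|---|---|
| north-west | 0.200 | 0.3 | 1.6 |
| north-west | 0.333 | 0.4 | 2.7 |
| north-west | 0.500 | 2.0 | 1.5 |
| north-west | 0.833 | 1.7 | 2.2 |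
| north-west | 1.33 | 2.9 | 2.2 |
| north-west | 2.50 | 4.3 | 1.4 |
| east | 0.417 | 1.0 | 3.1 |
| east | 0.833 | 2.3 | 2.5 |
| east | 1.33 | 4.3 | 2.4 |
| east | 1.50 | 4.8 | 3.4 |
| east | 2.00 | 5.3 | 3.3 |
| east | 2.50 | 5.2 | 2.4 |
| west | 0.200 | 0 | 2.1 |
| west | 0.667 | 2.8 | 3.0 |
| west | 1.00 | 3.8 | 2.2 |
| west | 1.50 | 4.7 | 2.6 |
| west | 2.50 | 5.9 | 1.1 |

(readings scatter by 0.5 percentage points)

- share of isomer of the product in isomer of the product plus target at 2.5 s
- share of isomer of the product in isomer of the product plus target at 3.0 min
- which of isomer of the product and target there is more of at 3.0 min

- a reading or a percentage of target counts all its forms, free or not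

The target readings do not climb with time while the isomer readings do, so I work in concentration and not in percent of the charge. The west run's mean target reading, 2.20%, is a [target] of 16.5 µM. Divided by [catalyst] this gives 6.60, and the same reading gives 7.50 in the east run and 8.06 in the north-west run, which I cannot tell apart within the scatter. Their mean, 7.39, I call the level ratio, [target] at its level over [catalyst].

With the same catalyst, the flask should hold the west run's [target] over less substrate: the level ratio gives 3.69%, a higher percentage than the west run's mean reading. The isomer flattens in percent of the charge, as the east run's last readings, 5.3% and 5.2%, show, so I carry over the west run's last reading, 5.9%. My share is then 61.5% at 3.0 min, with the isomer ahead.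

The forecast, which differs from my reckoning, gives 4% (0% to 12%) and 73% (62% to 84%) with isomer of the product ahead: “At 3 min I expect target near 3% and isomer near 8%”.

The flask gives 1.11% and 62.2%, with isomer of the product ahead, 5.93% against 3.60% of target.

    substrate ⇌ other conformer (K = 0.630, k = 0.0240 s⁻¹)
    substrate + catalyst → catalyst + target (k = 7200 M⁻¹ s⁻¹)
    catalyst + other conformer → catalyst + isomer of the product (k = 1600 M⁻¹ s⁻¹)
    substrate + target → side product (k = 1000 M⁻¹ s⁻¹)
    crystals ⇌ target, rate k5*(cs5 - [target]) while solid is left; crystals form when [target] > cs5 (solubility = 0.300 mM, k = 13.0 s⁻¹)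

One reason the share in this flask stands so high is that substrate consumes the target it also helps to make: with that step taken away, the share at 3.0 min is 10.8% instead of 62.2%. Both rates carry [substrate], so it cancels in this quasi-steady state, and [target] over [catalyst] stands at the ratio of the two constants, 7.20. The neighbour flask with 0.0042 mM of catalyst reckons, with my level ratio, to 6.21% of target; it holds 6.05%, which brings its share down to 49.4%.

The readings stem from a simulated flask on assumed constants.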